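West, south-east and east share a loading of 15 mol% and end at 61%, 63% and 61% at 6.00 h, though east holds 4.29 times west's charge.

| setting | west | south-east | east | north | winter | summer | noon | midnight |
|---|---|---|---|---|---|---|---|---|
| substrate | 0.28 M | 0.62 M | 1.2 M | 0.78 M | 1.5 M | 0.78 M | 0.25 M | 0.25 M |
| free catalyst | 15 mol% | 15 mol% | 15 mol% | 12 mol% | 10 mol% | 15 mol% | 25 mol% | 15 mol% |
| remark | run made earlier | run made earlier | run made earlier | run made earlier |  |  |  |  |
| time |  |  |  |  | 6.0 h | 6.0 h | 6.0 h | 6.0 h |

| run | time / h | product / % | substrate / % |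
|---|---|---|---|
| west | 1.33 | 15 | 75 |
| west | 2.50 | 24 | 64 |
| west | 4.00 | 42 | 52 |
| west | 5.00 | 50 | 37 |
| west | 6.00 | 61 | 31 |
| south-east | 1.33 | 11 | 74 |
| south-east | 2.50 | 27 | 58 |
| south-east | 4.00 | 45 | 45 |
| south-east | 5.00 | 55 | 31 |
| south-east | 6.00 | 63 | 27 |
| east | 1.33 | 14 | 73 |
| east | 2.50 | 29 | 58 |
| east | 4.00 | 43 | 42 |
| east | 5.00 | 53 | 32 |
| east | 6.00 | 61 | 27 |
| north | 1.33 | 16 | 76 |
| north | 2.50 | 19 | 68 |
| north | 4.00 | 35 | 55 |
| north | 5.00 | 42 | 41 |
| north | 6.00 | 53 | 38 |

(scatter of a reading: 2 percentage points)

1. ranking by amount of product, in percent of the substrate charged, from high to low, at 6.0 h (winter / summer / noon / midnight)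
2. the amount of product, in percent of the substrate charged of the flask you put first, at 6.0 h
3. the amount of product, in percent of the substrate charged of the flask you put last, at 6.0 h

- a reading or a percentage of product counts all its forms, free or not

1. Starting speed. Those readings differ by about the scatter of 2 percentage points, so I read the rate as zero order in substrate. I define n, the turnover frequency, as product made per catalyst per hour on this straight line: n = 0.685 h⁻¹. For north it gives 49.3% against 53% read.

2. Rate per flask. Multiplying n by the loading gives the share of the charge converted per hour: 0.171 h⁻¹ for noon, 0.103 h⁻¹ for summer and midnight, 0.0685 h⁻¹ for winter. Held to 6.0 h, the line gives winter 41.1%, summer and midnight 61.7%, and noon 103%, which is more than the charge, so noon must slow.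

3. The slowing. West still gains 11 points in its last interval with 0.0868 M of substrate left, so I place the crossing there and take the rate as pseudo-first-order below it. In noon that level is 34.7% of the charge, reached at 3.81 h. Midnight's line stops short of that point, at less than 65.3% converted.

4. My reckoning. Noon's remainder shrinks by a factor 0.340, which gives 88.2%. Winter comes last, and summer and midnight tie.

5. The forecast. It gives noon > summer > midnight > winter, top 85%, low 42%, and says of noon that “saturation fails as substrate runs out”. Unlike my tie, it ranks summer above midnight.

6. The result. The flasks give noon > summer > midnight > winter: noon 84.1%, summer 64.3%, midnight 59.3%, winter 43.8%. The forecast stands, and noon lies below my 88.2%.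

    substrate + free catalyst → catalyst intermediate A (k = 0.00590 L mol⁻¹ s⁻¹)
    catalyst intermediate A → catalyst intermediate B (k = 3.70 × 10⁻⁴ s⁻¹)
    catalyst intermediate B → free catalyst + product (k = 9.00 × 10⁻⁴ s⁻¹)
    2 catalyst intermediate A → spent catalyst (k = 1.30 × 10⁻⁴ L mol⁻¹ s⁻¹)
    crystals ⇌ product, rate k5*(cs5 - [product]) while solid is left; crystals form when [product] > cs5 (solubility = 0.350 M, k = 0.00220 s⁻¹)

In noon at 6.00 h, the capture of free catalyst by substrate has a half-life of 2.11 h, longer than the 0.52 h of catalyst intermediate A's passage and the 0.21 h of catalyst intermediate B's. Noon's catalyst stands 45.7% as catalyst intermediate A against 29.9% free at 3.00 h, but 21.8% against 61.1% at 6.00 h.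

7. A second flask. Noon read at 1.5 h is before my crossing, so n gives 25.7%. That flask holds 21.6%.

The readings are calculated on assumed constants; scatter was added.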